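**Retrosynthetic overview**

- Feature: the interflavone bond joins C3' of ring B of the 5,7-dihydroxyflavone (unit 1) to C8 of ring A of the 7-methoxyflavone (unit 2). Each of these carbons has an oxygen-bearing neighbour (C4'–OH and C8a–O1), so one silicon atom can tie the two oxygens together.
- Key disconnection: the C3'–C8 bond, made by palladium-catalysed intramolecular C–H arylation inside the di-tert-butylsilylene diether 12 (bromide on C3', C–H on C8). This closes a temporary seven-membered dioxasilepine, which TBAF opens again.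
- Diether 12 comes from bromophenol flavone 7, acetophenone 9 and tBu2Si(OTf)2. Flavone 7 is made by the chalcone route from phloroacetophenone and 3-bromo-4-hydroxybenzaldehyde.
- After the bridge is removed, the freed C8a hydroxyl and the acetyl group build the pyranone of unit 2 (Claisen–Schmidt condensation with 4-isopropoxybenzaldehyde, then I2/DMSO). BCl3 finally removes the four isopropyl ethers and leaves the C7 methyl ether.
- Ring order: pyranone of unit 1, then the dioxasilepine together with the biaryl bond, then the pyranone of unit 2.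

Key step: step 8

Remark 1: 2',6'-dihydroxy-4'-methoxyacetophenone (8) is taken as a purchasable compound.
Remark 2: any MOM ether lost under the hot I2/DMSO conditions of step 4 only gives phenol 7 early, so the crude product of step 4 is carried as a whole into step 5.
Remark 3: the target SMILES defines no stereocentre and no fixed biaryl axis, so no stereochemical control is planned.

**Route**

Step 1
Reactants: 1 2,4,6-trihydroxyacetophenone
Product: 2 1-(2-hydroxy-4,6-diisopropoxyphenyl)ethanone
Conditions: 2-bromopropane (2.3 eq), K2CO3 (2.5 eq), DMF, 60 °C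
Reagents that add atoms: 2-bromopropane, CC(C)Br
Why: Williamson O-alkylation takes the 4-hydroxyl and one ortho hydroxyl, whereas the last hydroxyl stays hydrogen-bonded to the acetyl carbonyl and is left free.

Step 2
Reactants: 3 3-bromo-4-hydroxybenzaldehyde
Product: 4 3-bromo-4-(methoxymethoxy)benzaldehyde
Conditions: MOMCl (1.3 eq), iPr2NEt (1.5 eq), CH2Cl2, 0 °C to rt
Reagents that add atoms: chloromethyl methyl ether, COCCl
Why: O-alkylation of the phenol to its MOM acetal removes the phenoxide that would deactivate the aldehyde in the aldol step, and the group can later be taken off without touching isopropyl ethers or the bromide.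

Step 3
Reactants: 2 1-(2-hydroxy-4,6-diisopropoxyphenyl)ethanone; 4 3-bromo-4-(methoxymethoxy)benzaldehyde
Product: 5 (E)-3-[3-bromo-4-(methoxymethoxy)phenyl]-1-(2-hydroxy-4,6-diisopropoxyphenyl)prop-2-en-1-one
Conditions: KOH (50% aq), EtOH, rt
Reagents that add atoms: none
Why: Claisen–Schmidt condensation of the methyl ketone enolate with a non-enolisable aldehyde, followed by E1cB dehydration, should give the thermodynamically preferred (E)-enone, with the MOM ether and the aryl bromide inert to KOH.

Step 4
Reactants: 5 (E)-3-[3-bromo-4-(methoxymethoxy)phenyl]-1-(2-hydroxy-4,6-diisopropoxyphenyl)prop-2-en-1-one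
Product: 6 3'-bromo-5,7-diisopropoxy-4'-(methoxymethoxy)flavone
Conditions: I2 (10 mol%), DMSO, 130 °C
Reagents that add atoms: none
Why: I2/DMSO oxidative cyclisation, in which 6-endo oxa-Michael addition of the 2'-hydroxyl to the enone gives the flavanone and iodine dehydrogenates it while DMSO reoxidises the HI formed.

Step 5
Reactants: 6 3'-bromo-5,7-diisopropoxy-4'-(methoxymethoxy)flavone
Product: 7 3'-bromo-4'-hydroxy-5,7-diisopropoxyflavone
Conditions: 3 M HCl, MeOH/THF, 50 °C
Reagents that add atoms: none
Why: acid-catalysed acetal exchange with methanol removes the MOM group, whereas aryl isopropyl ethers and the aryl bromide are stable to dilute HCl.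

Step 6
Reactants: 8 2',6'-dihydroxy-4'-methoxyacetophenone
Product: 9 1-(2-hydroxy-6-isopropoxy-4-methoxyphenyl)ethanone
Conditions: 2-bromopropane (1.2 eq), K2CO3 (1.2 eq), DMF, 40 °C
Reagents that add atoms: 2-bromopropane, CC(C)Br
Why: Williamson mono-O-alkylation, since after the first of the two equivalent hydroxyls has reacted the remaining one is held in a hydrogen bond to the carbonyl and resists a slight excess of the secondary bromide.

Step 7
Reactants: 7 3'-bromo-4'-hydroxy-5,7-diisopropoxyflavone; 10 di-tert-butylsilyl bis(trifluoromethanesulfonate); 9 1-(2-hydroxy-6-isopropoxy-4-methoxyphenyl)ethanone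
Product: 12 (2-acetyl-3-isopropoxy-5-methoxyphenoxy)[2-bromo-4-(5,7-diisopropoxy-4-oxo-4H-chromen-2-yl)phenoxy]di-tert-butylsilane, via aryloxysilyl triflate 11 (not isolated)
Conditions: 10 (1.1 eq), 2,6-lutidine, CH2Cl2, −40 to 0 °C; then 9 (1.3 eq), imidazole, DMF, rt to 45 °C
Reagents that add atoms: none
Why: stepwise nucleophilic substitution at silicon, in which the unhindered bromophenol displaces one triflate at low temperature, the bulky monotriflate 11 reacts only slowly with more 7, and the chelated phenol 9 is then attached under imidazole catalysis; silylating 7 first avoids the cyclic phenol–enol silylene that 9 could form with 10.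

Step 8
Reactants: 12 (2-acetyl-3-isopropoxy-5-methoxyphenoxy)[2-bromo-4-(5,7-diisopropoxy-4-oxo-4H-chromen-2-yl)phenoxy]di-tert-butylsilane
Product: 13 4-acetyl-6,6-di-tert-butyl-3-isopropoxy-1-methoxy-10-(5,7-diisopropoxy-4-oxo-4H-chromen-2-yl)dibenzo[d,f][1,3,2]dioxasilepine (the silicon-bridged C3'–C8 biaryl)
Conditions: Pd(OAc)2 (5 mol%), PCy3·HBF4 (10 mol%), PivOH (30 mol%), K2CO3 (2 eq), DMA, 110 °C
Reagents that add atoms: none
Why: Pd(OAc)2 is reduced in the flask to zerovalent palladium, which inserts into the C3'–Br bond; after bromide–pivalate exchange the C8–H bond, acidified by its two oxygen-bearing neighbours, is broken by concerted metalation–deprotonation to give an eight-membered diaryl palladacycle of divalent palladium, and reductive elimination forms the C3'–C8 bond. The closest known reaction type is the palladium-catalysed intramolecular direct arylation of bis(aryloxy)di-tert-butylsilanes, a pivalate-assisted C–H arylation that gives silicon-bridged 2,2'-biphenols. The one new ring, the seven-membered dibenzo-1,3,2-dioxasilepine, is closed by this C(sp2)–C(sp2) reductive elimination, the chain C8a–O–Si–O–C4' supplying the rest of the ring. No stereocentre is formed and the bridged biaryl axis is not configurationally fixed. The step needs site selectivity on ring A of unit 2 and preference for the intramolecular path: the tether reaches only a carbon ortho to the silylated oxygen, the other ortho carbon carries the acetyl group, C6–H would require a nine-membered ring, and K2CO3 is too weak to enolise the acetyl group for α-arylation.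

Step 9
Reactants: 13 silicon-bridged C3'–C8 biaryl
Product: 14 3'-(3-acetyl-2-hydroxy-4-isopropoxy-6-methoxyphenyl)-4'-hydroxy-5,7-diisopropoxyflavone
Conditions: TBAF (2.5 eq), AcOH (2.5 eq), THF, 0 °C to rt
Reagents that add atoms: none
Why: fluoride-induced desilylation cleaves both aryl–O–Si bonds, driven by the strong Si–F bond, and the acetic acid buffer returns the two phenols without exposing the flavone to free phenoxide and fluoride base.

Step 10
Reactants: 14 3'-(3-acetyl-2-hydroxy-4-isopropoxy-6-methoxyphenyl)-4'-hydroxy-5,7-diisopropoxyflavone; 15 4-isopropoxybenzaldehyde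
Product: 16 (E)-1-{2-hydroxy-3-[2-hydroxy-5-(5,7-diisopropoxy-4-oxo-4H-chromen-2-yl)phenyl]-6-isopropoxy-4-methoxyphenyl}-3-(4-isopropoxyphenyl)prop-2-en-1-one
Conditions: KOH (50% aq), EtOH, rt
Reagents that add atoms: none
Why: Claisen–Schmidt condensation at the only enolisable ketone with a non-enolisable aldehyde should give the (E)-chalcone, while the 4'-phenoxide formed in KOH lowers the electrophilicity of the unit 1 pyranone towards hydroxide.

Step 11
Reactants: 16 the chalcone of step 10
Product: 17 5,7,5'',4'''-tetraisopropyl ether of the target (4'-hydroxyl free)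
Conditions: I2 (10 mol%), DMSO, 130 °C
Reagents that add atoms: none
Why: I2/DMSO oxidative cyclisation, in which only the C8a hydroxyl freed in step 9 can add to the enone β-carbon through a six-membered ring (6-endo oxa-Michael) and the resulting flavanone is dehydrogenated; the 4'-hydroxyl of unit 1 would have to close a nine-membered ring.

Step 12
Reactants: 17 5,7,5'',4'''-tetraisopropyl ether of the target
Product: 18 target
Conditions: BCl3 (1 M in CH2Cl2, 10 eq), CH2Cl2, 0 °C to rt; then MeOH/H2O
Reagents that add atoms: none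
Why: Lewis acid dealkylation by BCl3 cleaves aryl isopropyl ethers through the secondary cation-like pathway, helped at the two peri positions by chelation to the C4 carbonyls, whereas the non-chelated aryl methyl ether at C7 of unit 2 should survive at this temperature.

**Compound list**

1 | 2,4,6-trihydroxyacetophenone (phloroacetophenone) | CC(=O)c1c(O)cc(O)cc1O | starting material
2 | 1-(2-hydroxy-4,6-diisopropoxyphenyl)ethanone | CC(=O)c1c(O)cc(OC(C)C)cc1OC(C)C | intermediate
3 | 3-bromo-4-hydroxybenzaldehyde | O=Cc1ccc(O)c(Br)c1 | starting material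
4 | 3-bromo-4-(methoxymethoxy)benzaldehyde | COCOc1ccc(C=O)cc1Br | intermediate
5 | (E)-3-[3-bromo-4-(methoxymethoxy)phenyl]-1-(2-hydroxy-4,6-diisopropoxyphenyl)prop-2-en-1-one | COCOc1ccc(/C=C/C(=O)c2c(O)cc(OC(C)C)cc2OC(C)C)cc1Br | intermediate
6 | 3'-bromo-5,7-diisopropoxy-4'-(methoxymethoxy)flavone | COCOc1ccc(cc1Br)-c1cc(=O)c2c(OC(C)C)cc(OC(C)C)cc2o1 | intermediate
7 | 3'-bromo-4'-hydroxy-5,7-diisopropoxyflavone | Oc1ccc(cc1Br)-c1cc(=O)c2c(OC(C)C)cc(OC(C)C)cc2o1 | intermediate
8 | 2',6'-dihydroxy-4'-methoxyacetophenone | CC(=O)c1c(O)cc(OC)cc1O | starting material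
9 | 1-(2-hydroxy-6-isopropoxy-4-methoxyphenyl)ethanone | CC(=O)c1c(O)cc(OC)cc1OC(C)C | intermediate
10 | di-tert-butylsilyl bis(trifluoromethanesulfonate) | CC(C)(C)[Si](OS(=O)(=O)C(F)(F)F)(OS(=O)(=O)C(F)(F)F)C(C)(C)C | starting material
11 | [2-bromo-4-(5,7-diisopropoxy-4-oxo-4H-chromen-2-yl)phenoxy]di-tert-butylsilyl trifluoromethanesulfonate | CC(C)(C)[Si](OS(=O)(=O)C(F)(F)F)(Oc1ccc(cc1Br)-c1cc(=O)c2c(OC(C)C)cc(OC(C)C)cc2o1)C(C)(C)C | intermediate
12 | (2-acetyl-3-isopropoxy-5-methoxyphenoxy)[2-bromo-4-(5,7-diisopropoxy-4-oxo-4H-chromen-2-yl)phenoxy]di-tert-butylsilane | CC(=O)c1c(OC(C)C)cc(OC)cc1O[Si](C(C)(C)C)(C(C)(C)C)Oc1ccc(cc1Br)-c1cc(=O)c2c(OC(C)C)cc(OC(C)C)cc2o1 | intermediate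
13 | 4-acetyl-6,6-di-tert-butyl-3-isopropoxy-1-methoxy-10-(5,7-diisopropoxy-4-oxo-4H-chromen-2-yl)dibenzo[d,f][1,3,2]dioxasilepine | CC(=O)c1c(OC(C)C)cc(OC)c2c1O[Si](C(C)(C)C)(C(C)(C)C)Oc1ccc(cc1-2)-c1cc(=O)c2c(OC(C)C)cc(OC(C)C)cc2o1 | intermediate
14 | 3'-(3-acetyl-2-hydroxy-4-isopropoxy-6-methoxyphenyl)-4'-hydroxy-5,7-diisopropoxyflavone | CC(=O)c1c(OC(C)C)cc(OC)c(c1O)-c1cc(ccc1O)-c1cc(=O)c2c(OC(C)C)cc(OC(C)C)cc2o1 | intermediate
15 | 4-isopropoxybenzaldehyde | CC(C)Oc1ccc(C=O)cc1 | starting material
16 | (E)-1-{2-hydroxy-3-[2-hydroxy-5-(5,7-diisopropoxy-4-oxo-4H-chromen-2-yl)phenyl]-6-isopropoxy-4-methoxyphenyl}-3-(4-isopropoxyphenyl)prop-2-en-1-one | CC(C)Oc1ccc(/C=C/C(=O)c2c(OC(C)C)cc(OC)c(c2O)-c2cc(ccc2O)-c2cc(=O)c3c(OC(C)C)cc(OC(C)C)cc3o2)cc1 | intermediate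
17 | 5,7,5'',4'''-tetraisopropyl ether of the target | COc1cc(OC(C)C)c2c(=O)cc(-c3ccc(OC(C)C)cc3)oc2c1-c1cc(-c2cc(=O)c3c(OC(C)C)cc(OC(C)C)cc3o2)ccc1O | intermediate
18 | target | COc1cc(O)c2c(=O)cc(-c3ccc(O)cc3)oc2c1-c1cc(-c2cc(=O)c3c(O)cc(O)cc3o2)ccc1O | target

**Step count and risks**

Total steps: 12. Longest linear sequence: 10 steps (step 1 or 2, then steps 3, 4, 5, 7, 8, 9, 10, 11, 12).

Steps most likely to fail:

Step 8. The C–H metalation has to occur at a carbon flanked on both sides by oxygen substituents. If it is slow, the arylpalladium intermediate may be protonated (loss of bromine without coupling), or the Si–O bonds may be cleaved by carbonate or pivalate at 110 °C before the ring closes. The fallback gives up the tether and makes the same bond by an intermolecular Suzuki–Miyaura coupling. It sets out from 6 and 9 and comes back at 14. Miyaura borylation of 6 (B2pin2, PdCl2(dppf), KOAc, dioxane, 90 °C) should give the 3'-pinacolboronate of 5,7-diisopropoxy-4'-(methoxymethoxy)flavone F1. Iodination of 9 ortho to its free hydroxyl (N-iodosuccinimide, catalytic TFA, MeCN, 0 °C) should give 1-(2-hydroxy-3-iodo-6-isopropoxy-4-methoxyphenyl)ethanone F2. Coupling of the two (Pd(OAc)2, SPhos, K3PO4, toluene/H2O, 90 °C) should give the 4'-O-MOM ether of 14 F3, and 3 M HCl in MeOH/THF at 50 °C then returns 14.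

Step 7. The bis-triflate may be substituted twice by the more reactive phenol 7 to give the symmetrical silane, and the hindered, chelated phenol 9 may attack the bulky silyl triflate too slowly, so that 11 is lost to adventitious water. The fallback uses silicon reagents that carry only one leaving group at each stage. It sets out from 7 and comes back at 12. Silylation of 7 with di-tert-butylchlorosilane (imidazole, DMF, rt) should give 3'-bromo-4'-(di-tert-butylsilyloxy)-5,7-diisopropoxyflavone F4. Its Si–H bond is then chlorinated (CuCl2, 2 eq, catalytic CuI, THF, rt) to the aryloxy(di-tert-butyl)chlorosilane F5. This is treated with the sodium phenoxide of 9 (NaH, DMF, 60 °C) to give 12.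

Step 10. Enolisation and condensation at the crowded acetyl group may be slow, and during long exposure to aqueous KOH hydroxide may open the pyranone of unit 1. The fallback replaces the chalcone route by a Baker–Venkataraman sequence without aqueous alkali. It sets out from 14, passes by 16 and step 11, and comes back at 17. Acylation of both phenols of 14 with 4-isopropoxybenzoyl chloride (pyridine, DMAP, CH2Cl2) should give the bis(4-isopropoxybenzoate) of 14 F6. KOtBu in THF (0 °C to rt) moves the aroyl group from the C8a oxygen to the acetyl carbon and gives the 1,3-diketone 4'-O-ester F7. Cyclodehydration (catalytic TsOH, toluene, 90 °C) closes the pyranone and gives the 4'-O-(4-isopropoxybenzoate) of 17 F8. Methanolysis (K2CO3, MeOH, rt) then gives 17.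

**Further compounds**

F1 | step 8 | 5,7-diisopropoxy-4'-(methoxymethoxy)-3'-(4,4,5,5-tetramethyl-1,3,2-dioxaborolan-2-yl)flavone | COCOc1ccc(cc1B1OC(C)(C)C(C)(C)O1)-c1cc(=O)c2c(OC(C)C)cc(OC(C)C)cc2o1
F2 | step 8 | 1-(2-hydroxy-3-iodo-6-isopropoxy-4-methoxyphenyl)ethanone | CC(=O)c1c(OC(C)C)cc(OC)c(I)c1O
F3 | step 8 | 3'-(3-acetyl-2-hydroxy-4-isopropoxy-6-methoxyphenyl)-5,7-diisopropoxy-4'-(methoxymethoxy)flavone | CC(=O)c1c(OC(C)C)cc(OC)c(c1O)-c1cc(ccc1OCOC)-c1cc(=O)c2c(OC(C)C)cc(OC(C)C)cc2o1
F4 | step 7 | 3'-bromo-4'-(di-tert-butylsilyloxy)-5,7-diisopropoxyflavone | CC(C)(C)[SiH](Oc1ccc(cc1Br)-c1cc(=O)c2c(OC(C)C)cc(OC(C)C)cc2o1)C(C)(C)C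
F5 | step 7 | [2-bromo-4-(5,7-diisopropoxy-4-oxo-4H-chromen-2-yl)phenoxy]di-tert-butylchlorosilane | CC(C)(C)[Si](Cl)(Oc1ccc(cc1Br)-c1cc(=O)c2c(OC(C)C)cc(OC(C)C)cc2o1)C(C)(C)C
F6 | step 10 | bis(4-isopropoxybenzoate) of 14 (esters on the C8a and C4' oxygens) | CC(=O)c1c(OC(C)C)cc(OC)c(c1OC(=O)c1ccc(OC(C)C)cc1)-c1cc(ccc1OC(=O)c1ccc(OC(C)C)cc1)-c1cc(=O)c2c(OC(C)C)cc(OC(C)C)cc2o1
F7 | step 10 | 1-(4-isopropoxyphenyl)propane-1,3-dione attached through C3 to the acetophenone ring of 14, with the 4'-O-(4-isopropoxybenzoate) kept | CC(C)Oc1ccc(cc1)C(=O)CC(=O)c1c(OC(C)C)cc(OC)c(c1O)-c1cc(ccc1OC(=O)c1ccc(OC(C)C)cc1)-c1cc(=O)c2c(OC(C)C)cc(OC(C)C)cc2o1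
F8 | step 10 | 4'-O-(4-isopropoxybenzoate) of 17 | COc1cc(OC(C)C)c2c(=O)cc(-c3ccc(OC(C)C)cc3)oc2c1-c1cc(-c2cc(=O)c3c(OC(C)C)cc(OC(C)C)cc3o2)ccc1OC(=O)c1ccc(OC(C)C)cc1
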